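Everything rests on cutting both phloroglucinol rings A out of the biflavanone. In each half the arc C5–C6–C7–C8, oxygenated at C5 and C7, is an acetoacetate chain. The C4a–C8a edge shared by rings A and C is the C5=C6 bond of a 2,3-dihydro-4-pyranone. One operation joins two silyloxydienes to a dibromide at C8–C8a and C4a–C5 of each half; loss of HBr and methanol then makes both arenes with free phenols. The precursor is the C2-symmetric trans,trans 3,3'-dimer of (S)-5-bromo-2-(4-methoxyphenyl)-2,3-dihydropyran-4-one, made by oxidative dimerisation of a hetero-Diels–Alder adduct. A final enol silane protonation inverts one C3.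

Key step: step 6

Remark on locants: in the bipyranones the second ring carries primes; in the biflavanones ring B carries primes, the second flavanone unit double primes and its ring B triple primes.
Remark on the catalyst: the S ligand in step 1 is assigned by analogy with Ti–BINOL allylation and aldol additions to aryl aldehydes (Si-face attack); the R ligand would be taken if the sense proved opposite.

Step 1
Reactants: 1 (E)-1-methoxy-3-(trimethylsilyloxy)buta-1,3-diene; 2 4-methoxybenzaldehyde
Product: 4 (S)-2-(4-methoxyphenyl)-2,3-dihydro-4H-pyran-4-one, via silylated aldol adduct 3 (not isolated)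
Conditions: (S)-BINOL (20 mol %), Ti(OiPr)4 (10 mol %), 4 Å MS, Et2O, −20 °C; then cat. TFA, CH2Cl2, 0 °C
Reagents that add atoms: none
Why: Catalytic asymmetric hetero-Diels–Alder reaction in its Mukaiyama aldol–cyclisation form: the titanium BINOLate shields the Re face of the aldehyde, the diene terminus adds to the Si face and sets C2 as S, and acid closes the ring by addition–elimination at the methoxyenone.

Step 2
Reactants: 4 (S)-2-(4-methoxyphenyl)-2,3-dihydro-4H-pyran-4-one (two molecules)
Product: 6 (2S,2'S,3R,3'R)-2,2'-bis(4-methoxyphenyl)-2,2',3,3'-tetrahydro-[3,3'-bi(4H-pyran)]-4,4'-dione (trans,trans; C2-symmetric), via lithium enolate 5 (not isolated)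
Conditions: LiN(iPr)2 (1.05 equiv), THF, −78 °C; CuCl2 (1.1 equiv), DMF, −78 → −20 °C
Reagents that add atoms: none
Why: Oxidative enolate homocoupling: kinetic deprotonation of the vinylogous ester at C3, one-electron oxidation by divalent copper and C3–C3' bond formation on the face of each ring opposite its C2 aryl group should set both new centres as R (trans,trans), and any minor R monomer should end up mainly in a separable heterochiral dimer, which raises the enantiomeric purity of the homochiral product.

Step 3
Reactants: 6 trans,trans bipyranone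
Product: 7 (2S,2'S,3R,3'R)-5,5'-dibromo-2,2'-bis(4-methoxyphenyl)-2,2',3,3'-tetrahydro-[3,3'-bi(4H-pyran)]-4,4'-dione (trans,trans)
Conditions: NBS (2.1 equiv), CH2Cl2, 0 °C, dark
Reagents that add atoms: N-bromosuccinimide, O=C1CCC(=O)N1Br
Why: Electrophilic α-halogenation of a vinylogous ester: the enol ether carbon C5 is by far the most nucleophilic site, bromine attack there and loss of H-5 restore the enone, and the neutral medium leaves C2 and C3 untouched.

Step 4
Reactants: 8 methyl acetoacetate
Product: 9 methyl 3-(trimethylsilyloxy)but-2-enoate (E/Z mixture)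
Conditions: TMSCl, Et3N, hexane, rt
Reagents that add atoms: chlorotrimethylsilane, C[Si](C)(C)Cl
Why: Silyl enol ether formation by O-silylation of the enol of a β-keto ester under amine base; the alkene geometry is of no consequence later.

Step 5
Reactants: 9 methyl 3-(trimethylsilyloxy)but-2-enoate
Product: 11 1-methoxy-1,3-bis(trimethylsilyloxy)buta-1,3-diene, via lithium dienolate 10 (not isolated)
Conditions: LiN(iPr)2, THF, −78 °C; TMSCl, −78 → 0 °C
Reagents that add atoms: chlorotrimethylsilane, C[Si](C)(C)Cl
Why: Kinetic γ-deprotonation of the silyloxycrotonate and O-silylation of the extended enolate, the standard preparation of this 1,3-bis(silyloxy)diene.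

Step 6
Reactants: 7 trans,trans dibromobipyranone; 11 1-methoxy-1,3-bis(trimethylsilyloxy)buta-1,3-diene (two molecules incorporated)
Product: 14 (2S,3R,2''S,3''R)-5,5'',7,7''-tetrahydroxy-4',4'''-dimethoxy-3,3''-biflavanone (trans,trans; C2-symmetric), via bis-cycloadduct 12 (not isolated), via tetrakis-TMS ether 13 (not isolated)
Conditions: TMSOTf (3 equiv), 2,6-lutidine (8 equiv), 11 (5 equiv), CH2Cl2, −78 °C → rt; then 1 M HCl, THF, 0 °C
Reagents that add atoms: none
Why: Proposed new method: O-silylation of each vinylogous ester carbonyl gives a 4-silyloxy-5-bromo-2,3-dihydropyrylium ion, the CH2 terminus of 11 adds to its C6 (C8–C8a), and the α-bromo enol silane left behind closes through C5 onto the silylated ester carbon of the same chain (C4a–C5), so that each ring A forms by a stepwise formal [4+2] whose second bond is a 6-(enolexo)-exo-trig closure, giving 12. The closest known reaction types are conjugate addition and cyclohexene annulation of silyloxydienes on 4-silyloxybenzopyrylium triflates and the Diels–Alder–elimination benzannulation of haloquinones with this same diene, none of them on a 2,3-dihydro-4-pyranone. Since H-8a and the bromine at C4a are cis and H-8a is not acidic, aromatisation is steered through silyl triflate ionisation of the C5 methoxy group and loss of one H-8 to a 5,7-bis(silyloxy)cyclohexa-1,3-diene, from which lutidine removes H-8a with loss of bromide under the pull of aromaticity to give 13, and dilute acid then frees the four phenols. Regiochemistry follows from polarity, the nucleophilic CH2 going to the oxocarbenium carbon and the bromine-bearing carbon to the ketene acetal carbon, while closure through the central diene carbon onto C4 would give a bridged ring that cannot aromatise as long as ring C is intact. The selectivity needed is ring closure and loss of HBr ahead of expulsion of O1 from C8a, and it is served by O1 being a secondary alkoxide leaving group instead of a phenoxide, by the amine-buffered medium that keeps free acid and free enolate away, and by the low temperature. The centres made in 12 at C4a, C5 and C8a are erased on aromatisation, so no permanent stereocentre is set, and C2 and C3 enter in their most stable trans arrangement and meet no base strong enough to enolise C4.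

Step 7
Reactants: 14 trans,trans biflavanone
Product: 16 (2S,3R,2''S,3''S)-5,5'',7,7''-tetrahydroxy-4',4'''-dimethoxy-3,3''-biflavanone (trans,cis; target), via pentakis-TMS mono-enol silane 15 (not isolated)
Conditions: TMSOTf (5.2 equiv), Et3N (8 equiv), CH2Cl2, −20 → 0 °C; then 1 M HCl, THF, 0 °C
Reagents that add atoms: none
Why: Soft enolisation to a silyl enol ether followed by kinetic protonation: once the four phenols are capped, one C4 ketone becomes its enol silane without a free enolate ever forming (a free enolate would expel the O1 phenoxide, open ring C and scramble C2, which is why equilibration with base is avoided), the second enolisation should be slower because it would build a strained tetrasubstituted 1,3-diene, and the proton then enters C3'' on the face away from the pseudoaxial 2''-aryl group, which places the C3–C3'' bond cis to that aryl group and sets C3'' as S.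

Compound list
1 | (E)-1-methoxy-3-(trimethylsilyloxy)buta-1,3-diene | CO/C=C/C(=C)O[Si](C)(C)C | starting material
2 | 4-methoxybenzaldehyde | COc1ccc(C=O)cc1 | starting material
3 | (S,E)-1-methoxy-5-(4-methoxyphenyl)-5-(trimethylsilyloxy)pent-1-en-3-one | CO/C=C/C(=O)C[C@H](O[Si](C)(C)C)c1ccc(OC)cc1 | intermediate
4 | (S)-2-(4-methoxyphenyl)-2,3-dihydro-4H-pyran-4-one | COc1ccc([C@H]2OC=CC(=O)C2)cc1 | intermediate
5 | lithium (S)-2-(4-methoxyphenyl)-2H-pyran-4-olate | COc1ccc([C@H]2OC=CC(O[Li])=C2)cc1 | intermediate
6 | (2S,2'S,3R,3'R)-2,2'-bis(4-methoxyphenyl)-2,2',3,3'-tetrahydro-[3,3'-bi(4H-pyran)]-4,4'-dione | COc1ccc([C@H]2OC=CC(=O)[C@@H]2[C@H]2C(=O)C=CO[C@@H]2c2ccc(OC)cc2)cc1 | intermediate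
7 | (2S,2'S,3R,3'R)-5,5'-dibromo-2,2'-bis(4-methoxyphenyl)-2,2',3,3'-tetrahydro-[3,3'-bi(4H-pyran)]-4,4'-dione | COc1ccc([C@H]2OC=C(Br)C(=O)[C@@H]2[C@H]2C(=O)C(Br)=CO[C@@H]2c2ccc(OC)cc2)cc1 | intermediate
8 | methyl acetoacetate | COC(=O)CC(C)=O | starting material
9 | methyl 3-(trimethylsilyloxy)but-2-enoate (E/Z mixture) | COC(=O)C=C(C)O[Si](C)(C)C | intermediate
10 | lithium 1-methoxy-3-(trimethylsilyloxy)buta-1,3-dien-1-olate | COC(O[Li])=CC(=C)O[Si](C)(C)C | intermediate
11 | 1-methoxy-1,3-bis(trimethylsilyloxy)buta-1,3-diene | COC(O[Si](C)(C)C)=CC(=C)O[Si](C)(C)C | intermediate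
12 | bis-cycloadduct: each half a 4a-bromo-5-methoxy-5,7-bis(trimethylsilyloxy)-4a,5,8,8a-tetrahydrochroman-4-one; C2 and C3 as in 7, transient centres C4a, C5 and C8a left open | COc1ccc([C@H]2OC3CC(O[Si](C)(C)C)=CC(OC)(O[Si](C)(C)C)C3(Br)C(=O)[C@@H]2[C@H]2C(=O)C3(Br)C(CC(O[Si](C)(C)C)=CC3(OC)O[Si](C)(C)C)O[C@@H]2c2ccc(OC)cc2)cc1 | intermediate
13 | (2S,3R,2''S,3''R)-4',4'''-dimethoxy-5,5'',7,7''-tetrakis(trimethylsilyloxy)-3,3''-biflavanone | COc1ccc([C@H]2Oc3cc(O[Si](C)(C)C)cc(O[Si](C)(C)C)c3C(=O)[C@@H]2[C@H]2C(=O)c3c(O[Si](C)(C)C)cc(O[Si](C)(C)C)cc3O[C@@H]2c2ccc(OC)cc2)cc1 | intermediate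
14 | (2S,3R,2''S,3''R)-5,5'',7,7''-tetrahydroxy-4',4'''-dimethoxy-3,3''-biflavanone | COc1ccc([C@H]2Oc3cc(O)cc(O)c3C(=O)[C@@H]2[C@H]2C(=O)c3c(O)cc(O)cc3O[C@@H]2c2ccc(OC)cc2)cc1 | intermediate
15 | tetrakis(trimethylsilyl) ether of 14 with the second unit as its 4''-trimethylsilyloxy-2''H-chromene (C3''=C4'' enol silane) | COc1ccc([C@H]2Oc3cc(O[Si](C)(C)C)cc(O[Si](C)(C)C)c3C(=O)[C@@H]2C2=C(O[Si](C)(C)C)c3c(O[Si](C)(C)C)cc(O[Si](C)(C)C)cc3O[C@@H]2c2ccc(OC)cc2)cc1 | intermediate
16 | (2S,3R,2''S,3''S)-5,5'',7,7''-tetrahydroxy-4',4'''-dimethoxy-3,3''-biflavanone | COc1ccc([C@H]2Oc3cc(O)cc(O)c3C(=O)[C@@H]2[C@@H]2C(=O)c3c(O)cc(O)cc3O[C@@H]2c2ccc(OC)cc2)cc1 | target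

Total step count: 7. Longest linear sequence: 5 (steps 1, 2, 3, 6, 7).

Steps most likely to fail

Step 6.
- **Risk:** The second C–C bond may form too slowly, so that O1 leaves C8a or bromine is transferred from C4a to the excess diene. Ring C then opens and aromatisation takes the wrong course. The cationic intermediates may also ionise at the p-methoxybenzylic C2.
- **Fallback (known chemistry, from 2 back to 14):** Ring A is bought instead of built. Claisen–Schmidt condensation of 2 with commercial 2'-hydroxy-4',6'-bis(methoxymethoxy)acetophenone (KOH, EtOH) gives the chalcone F1. NaOAc in refluxing EtOH closes it by oxa-Michael addition to the racemic flavanone F2. Preparative HPLC on a polysaccharide chiral phase resolves this to the (S)-flavanone F3. Enolate formation at −78 °C and CuCl2 coupling as in step 2 give the tetrakis(methoxymethyl) biflavanone F4, and HCl in MeOH frees 14.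

Step 7.
- **Risk:** Enolisation of the hindered ketone may be sluggish, single versus double enolisation may be poorly controlled, and the facial preference in the protonation may be modest. Recovered 14 would be resubmitted.
- **Fallback (from 6 back to 16):** The inversion is moved ahead of the benzannulation. One equivalent of LiN(iPr)2 at −78 °C converts 6 into its mono-enolate. Quenching with a hindered phenol protonates C3' opposite the aryl group and gives the trans,cis bipyranone F5. NBS as in step 3 gives the trans,cis dibromide F6, and the conditions of step 6 then lead directly to 16.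

Step 2.
- **Risk:** The enolate may open by loss of O1, copper-mediated α-chlorination may compete, and facial selectivity in the coupling may be low.
- **Fallback (from 2 back to 6):** The C3–C3' bond is bought as the central bond of succinic acid.
  - Succinyl chloride and N,O-dimethylhydroxylamine hydrochloride (pyridine) give the succinic bis(N-methoxy-N-methylamide) F7.
  - (Z)-2-Ethoxyvinyllithium (2.2 equiv, −78 °C) gives the bis(ethoxyenone) F8.
  - TBSOTf/Et3N gives the bis(silyl dienol ether) F9.
  - A double hetero-Diels–Alder reaction of F9 with 2 follows, under a trans-selective chiral zirconium BINOLate (Zr(OtBu)4, 3,3'-diiodo-BINOL of the enantiomer that gives Si-face attack, n-PrOH). TFA then gives 6.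

Further compounds
F1 | step 6 | (E)-1-[2-hydroxy-4,6-bis(methoxymethoxy)phenyl]-3-(4-methoxyphenyl)prop-2-en-1-one | COCOc1cc(O)c(C(=O)/C=C/c2ccc(OC)cc2)c(OCOC)c1
F2 | step 6 | racemic 5,7-bis(methoxymethoxy)-2-(4-methoxyphenyl)chroman-4-one | COc1ccc(C2CC(=O)c3c(OCOC)cc(OCOC)cc3O2)cc1
F3 | step 6 | (S)-5,7-bis(methoxymethoxy)-2-(4-methoxyphenyl)chroman-4-one | COc1ccc([C@H]2Oc3cc(OCOC)cc(OCOC)c3C(=O)C2)cc1
F4 | step 6 | (2S,3R,2''S,3''R)-4',4'''-dimethoxy-5,5'',7,7''-tetrakis(methoxymethoxy)-3,3''-biflavanone | COc1ccc([C@H]2Oc3cc(OCOC)cc(OCOC)c3C(=O)[C@@H]2[C@H]2C(=O)c3c(OCOC)cc(OCOC)cc3O[C@@H]2c2ccc(OC)cc2)cc1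
F5 | step 7 | (2S,2'S,3R,3'S)-2,2'-bis(4-methoxyphenyl)-2,2',3,3'-tetrahydro-[3,3'-bi(4H-pyran)]-4,4'-dione (trans,cis) | COc1ccc([C@H]2OC=CC(=O)[C@@H]2[C@@H]2C(=O)C=CO[C@@H]2c2ccc(OC)cc2)cc1
F6 | step 7 | (2S,2'S,3R,3'S)-5,5'-dibromo-2,2'-bis(4-methoxyphenyl)-2,2',3,3'-tetrahydro-[3,3'-bi(4H-pyran)]-4,4'-dione (trans,cis) | COc1ccc([C@H]2OC=C(Br)C(=O)[C@@H]2[C@@H]2C(=O)C(Br)=CO[C@@H]2c2ccc(OC)cc2)cc1
F7 | step 2 | N,N'-dimethoxy-N,N'-dimethylsuccinamide | CON(C)C(=O)CCC(=O)N(C)OC
F8 | step 2 | (1E,7E)-1,8-diethoxyocta-1,7-diene-3,6-dione | CCO/C=C/C(=O)CCC(=O)/C=C/OCC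
F9 | step 2 | (1E,3Z,5Z,7E)-3,6-bis(tert-butyldimethylsilyloxy)-1,8-diethoxyocta-1,3,5,7-tetraene | CCO/C=C/C(O[Si](C)(C)C(C)(C)C)=C/C=C(O[Si](C)(C)C(C)(C)C)/C=C/OCC
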